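Ns = 2-nitrophenylsulfonyl. Indole numbering (N1, C2, C3, C3a, C4–C7, C7a) is used for all compounds, including the monocyclic precursors.

## The problem

Compound 10 is a flat, achiral indole. No stereocentre has to be set, and the whole difficulty is positional. The benzenoid ring (C3a, C4, C5, C6, C7, C7a) is pentasubstituted, with four neighbours in a row (N1 on C7a, Br on C7, OMe on C6, Br on C5) and hydrogen only on C4. In an intact indole, C3 and then C2 are far more nucleophilic than any benzenoid carbon. C5–Br and C7–Br must therefore be in place before the indole π system exists, whereas C3–Br can and should come last. The N1–C7a bond lies meta to the C6 oxygen, so the oxygen cannot guide an electrophilic amination to C7a, and a halide handle there would have to be told apart from the bromines that must stay. The feature that opens the problem is that C3a is para to C6 and the two bromines flank C6. The carbocycle together with C3, C2 and N1 is therefore a 4-(2-aminoethyl)-2,6-dibromophenol, with a local mirror plane through C3a and C6 that makes C4 and C7a equivalent. Once that ring is dearomatised to a cyclohexa-2,5-dienone, C7a is the β-carbon of the enone C7a=C7–C6=O and stands in a 1,5-relation to the nitrogen (N1–C2–C3–C3a–C7a), which inverts the polarity mismatch. The three C–Br bonds rule out hydrogenolysis, dissolving metals, organolithium reagents and Pd(0), and the N–H 3-bromoindole tolerates neither strong acid nor excess halogen, so it must be formed at the very end.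

## Retrosynthesis

**10 ⇒ 9 ⇒ 8 (C3–Br, then the C2=C3 π bond).** C3 is the innate site of electrophilic attack in indole 9, so this bromine needs no control element and is removed first. Going one level further back to indoline 8 costs nothing in the forward sense. An N-halo reagent dehydrogenates an N–H indoline, and the same reagent then brominates C3. C5 and C7, where an indoline would otherwise be brominated, are already occupied in 8. The forward reaction only has to stop before C2 is touched.

**8 ⇒ 7 ⇒ 6 (O–CH3 and N1–S).** The methyl group is cut while N1 is still sulfonylated, because a free indoline N–H would compete for the alkylating agent. The sulfonyl group is a nosyl group, the one common N-blocking group that leaves by attack of a soft nucleophile on its own ring. No reductant, metal or strong acid then meets the aryl bromides. Both operations share base and solvent and can be run in one flask through 7.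

**6 ⇒ 5 ⇒ 4 ⇒ 3 (N1–C7a, the key cut).** The neighbouring cuts (C3–C3a, N1–C2) lead to anilines or nitroarenes that keep the full unsymmetrical 1,2,3,4-pattern on the ring, so they only move the regiochemical problem. Cutting N1–C7a returns the carbocycle to the mirror-symmetric phenol 3, in which N1, C2 and C3 are already attached. The forward reaction is a net C–H amination meta to a phenol, which the arene itself cannot do. It is reached by oxidative dearomatization to the 4-methoxydienone 4, 5-exo-trig aza-Michael closure to the hydroindolone 5, and loss of methanol with rearomatization to 6. It requires that methanol, not nitrogen, is captured at C3a, that nitrogen adds before the side chain migrates, and that both bromines stay. The precursor is monocyclic and symmetric, and the product holds the complete bicyclic skeleton with four of the five benzenoid substituents in place.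

**3 ⇒ 2 (C5–Br and C7–Br).** With the para position of the phenol occupied by the side chain, the two ortho positions are the only activated sites. The pattern is fixed by constitution and not by relative rates. The nosyl ring is strongly deactivated and does not compete.

**2 ⇒ 1 (N–S).** This leaves tyramine 1, a bulk amine that supplies all eight ring carbons, the nitrogen and the oxygen of the target. The sulfonyl group shields the amine from bromine and iodine(III). It makes N–H acidic enough for a mildly catalysed conjugate addition. It also leaves N1 non-basic after closure, so that the C7 bromide is not displaced.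

## Roads not taken

**Alternative 1:** (the most obvious) Cut all three C–Br bonds, back to 6-methoxy-1H-indole A1. The forward key step is electrophilic bromination.
- On A1 itself the first bromine goes to C3 (3-bromo-6-methoxy-1H-indole A3) and the next to C2, so the benzenoid ring is reached only after the pyrrole ring is spent.
- The workable form reduces A1 to 6-methoxyindoline A2, in which C5 and C7 are activated by both heteroatoms, dibrominates it to 8, and then joins the end game used here.
- The chosen plan is better because in A2 the reagent that must brominate twice can also dehydrogenate the N–H indoline. Every molecule that becomes an indole early is brominated in the wrong ring, so the outcome hangs on relative rates.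
- An N-acyl block stops the oxidation but takes electron density and space from C7.
- The C2–C3 bond is reduced only to be oxidised again, and nothing is constructed, since A1 already holds every ring atom.
- The step count is similar, but in the chosen plan C5 and C7 are the only open activated positions of the phenol.

**Alternative 2:** Cut C3–C3a and N1–C2 (Bartoli indole synthesis). The forward key step is attack of three equivalents of a vinyl Grignard reagent on 1,3-dibromo-2-methoxy-4-nitrobenzene A4. The bromine ortho to the nitro group steers the [3,3] shift to the free ortho carbon, which gives 9 directly.
- The chosen plan is better because A4 has its nitro group meta to the methoxy group and next to a bromine, a pattern no direct substitution delivers.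
- Nitration of 2,6-dibromoanisole A5 goes para to oxygen.
- Bromination in the meta-nitrophenol ether series also fills the position para to oxygen.
- The run-up with blocking groups would be longer than the whole present route.
- The Grignard reagent can also exchange with the C–Br bond activated by the nitro group.

**Alternative 3:** Cut N1–C7a on the intact arene by nitrene C–H insertion (Hemetsberger–Knittel synthesis). 3,5-Dibromo-4-methoxybenzaldehyde A6 is condensed with an azidoacetate ester to methyl (Z)-2-azido-3-(3,5-dibromo-4-methoxyphenyl)acrylate A7. Thermolysis of A7 gives methyl 5,7-dibromo-6-methoxy-1H-indole-2-carboxylate A8.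
- This uses the same mirror symmetry and the same bond as the chosen plan.
- The chosen plan is better because the C2 ester is extraneous. It has to be saponified to 5,7-dibromo-6-methoxy-1H-indole-2-carboxylic acid A9 and removed by a hot, usually copper-assisted decarboxylation, conditions under which aryl bromides are at risk of protodebromination and coupling.
- Two carbons and two nitrogens are introduced only to be discarded, an energetic azide is heated, and the step count is no lower.

Key step: step 3

Assumption: the target has no stereocentre and no chirality axis, so the demand for a single enantiomer is met by the constitution alone. The stereocentres of 5 are transient and are erased in the same flask.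

## Route

Step 1
Reactants: 1 tyramine (4-(2-aminoethyl)phenol)
Product: 2 N-[2-(4-hydroxyphenyl)ethyl]-2-nitrobenzenesulfonamide
Conditions: 2-NsCl (1.0 equiv), NaHCO3, THF/H2O, 0 °C → rt
Reagents that add atoms: 2-nitrobenzenesulfonyl chloride, O=S(=O)(Cl)c1ccccc1[N+](=O)[O-]
Why: Schotten–Baumann sulfonylation; at bicarbonate pH the phenol is not ionised and the primary amine is by far the better nucleophile, so only nitrogen should react.

Step 2
Reactants: 2 N-[2-(4-hydroxyphenyl)ethyl]-2-nitrobenzenesulfonamide
Product: 3 N-[2-(3,5-dibromo-4-hydroxyphenyl)ethyl]-2-nitrobenzenesulfonamide
Conditions: Br2 (2.1 equiv), AcOH, rt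
Reagents that add atoms: bromine, BrBr
Why: Electrophilic aromatic bromination of a para-substituted phenol, whose two ortho carbons (future C5 and C7) are the only activated positions. The nitroarene ring is inert and the sulfonamide nitrogen is not oxidised.

Step 3
Reactants: 3 N-[2-(3,5-dibromo-4-hydroxyphenyl)ethyl]-2-nitrobenzenesulfonamide
Product: 6 5,7-dibromo-1-(2-nitrophenylsulfonyl)indolin-6-ol, via methoxydienone 4 (not isolated), via cis-hydroindolone 5 (not isolated)
Conditions: PhI(OAc)2 (1.1 equiv), MeOH, 0 °C; evaporate (toluene chase); Et3N (0.3 equiv), CH2Cl2, rt; then MsOH (3 equiv), rt → 40 °C
Reagents that add atoms: methanol, CO (its OCH3 group is held by 4 and 5 and leaves again as methanol before 6)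
Why: Ligand exchange of the phenol at iodine(III) and two-electron oxidation give a phenoxenium equivalent that methanol captures at the para carbon (future C3a), because the only internal alternative, ipso attack of the sulfonamide, would close a four-membered ring; this is the standard oxidative dearomatization of 4-alkylphenols, also well known for 2,6-dibromophenols of the bromotyrosine type. In dienone 4 the two CH β-carbons are enantiotopic, so attack of nitrogen on either one leads to the same constitution and no regiochemical choice exists. The amine-catalysed aza-Michael addition closes the pyrrolidine ring (N1–C7a) in the 5-exo-trig mode, the closest known reaction types being the cyclization of sulfonamide- and carbamate-tethered cyclohexadienones to cis-hydroindolones and, in the ortho-quinone series, the closure of oxidised catecholamines to hydroxyindolines. The two-carbon tether delivers nitrogen on the face that bears C3, so 5 is cis-fused; C3a, C7a and C7 are transient stereocentres, formed as a racemate and all erased in the next event. Acid enolises the α-bromoketone towards C7, and the resulting cyclohexadienol is formally a methanol adduct of an arene, which ionises at C3a, loses H-7a and gives phenol 6; this is the known addition–rearomatization mode of para-quinol ethers that places a nucleophile meta to the phenol oxygen. The α-bromines lower the LUMO of the dienone and speed the addition, while N1, fully substituted and non-basic after closure, cannot displace the C7 bromide to an aziridine, and no base strong enough to eliminate HBr is present. The selectivity that is needed is N-closure before a 1,2-shift of the side chain, and it is secured by forming N1–C7a under mild base before any strong acid is added.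

Step 4
Reactants: 6 5,7-dibromo-1-(2-nitrophenylsulfonyl)indolin-6-ol
Product: 8 5,7-dibromo-6-methoxyindoline, via nosylindoline methyl ether 7 (not isolated)
Conditions: K2CO3 (4 equiv), MeI (1.3 equiv), DMF, rt; then PhSH (2.5 equiv), rt → 40 °C
Reagents that add atoms: iodomethane, CI
Why: Williamson O-methylation of the acidic 2,6-dibromophenol while N1 is still blocked, then Fukuyama denosylation, in which the thiolate adds to the ipso carbon of the nitroarene (Meisenheimer adduct) and the sulfonamide collapses with loss of SO2. No reductant or metal is involved, so both C–Br bonds should survive, and surplus iodomethane is scavenged by the thiolate.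

Step 5
Reactants: 8 5,7-dibromo-6-methoxyindoline
Product: 10 3,5,7-tribromo-6-methoxy-1H-indole, via 5,7-dibromo-6-methoxy-1H-indole 9 (not isolated)
Conditions: NBS (2.05 equiv, two portions), NaHCO3, DMF, −10 °C → rt, dark
Reagents that add atoms: N-bromosuccinimide, O=C1CCC(=O)N1Br
Why: N-Bromination of the indoline and loss of HBr give the 3H-indole, which tautomerises to 9 (dehydrogenation of indolines by N-halo reagents); C5 and C7, where an indoline would otherwise be brominated, are already filled. The second equivalent brominates 9 at C3, the innate site of electrophilic substitution of indoles, and bicarbonate removes the HBr that would harm the product.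

## Compound list

1 | tyramine, 4-(2-aminoethyl)phenol | NCCc1ccc(O)cc1 | starting material
2 | N-[2-(4-hydroxyphenyl)ethyl]-2-nitrobenzenesulfonamide | O=S(=O)(NCCc1ccc(O)cc1)c1ccccc1[N+](=O)[O-] | intermediate
3 | N-[2-(3,5-dibromo-4-hydroxyphenyl)ethyl]-2-nitrobenzenesulfonamide | O=S(=O)(NCCc1cc(Br)c(O)c(Br)c1)c1ccccc1[N+](=O)[O-] | intermediate
4 | N-[2-(3,5-dibromo-1-methoxy-4-oxocyclohexa-2,5-dien-1-yl)ethyl]-2-nitrobenzenesulfonamide | COC1(CCNS(=O)(=O)c2ccccc2[N+](=O)[O-])C=C(Br)C(=O)C(Br)=C1 | intermediate (not isolated)
5 | cis-5,7-dibromo-3a-methoxy-1-(2-nitrophenylsulfonyl)-1,2,3,3a,7,7a-hexahydro-6H-indol-6-one (racemic, 3a-OMe and 7a-H on the same face, C7 undefined) | CO[C@]12CCN(S(=O)(=O)c3ccccc3[N+](=O)[O-])[C@H]1C(Br)C(=O)C(Br)=C2 | intermediate (not isolated)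
6 | 5,7-dibromo-1-(2-nitrophenylsulfonyl)indolin-6-ol | Oc1c(Br)cc2c(c1Br)N(S(=O)(=O)c1ccccc1[N+](=O)[O-])CC2 | intermediate
7 | 5,7-dibromo-6-methoxy-1-(2-nitrophenylsulfonyl)indoline | COc1c(Br)cc2c(c1Br)N(S(=O)(=O)c1ccccc1[N+](=O)[O-])CC2 | intermediate (not isolated)
8 | 5,7-dibromo-6-methoxyindoline | COc1c(Br)cc2c(c1Br)NCC2 | intermediate
9 | 5,7-dibromo-6-methoxy-1H-indole | COc1c(Br)cc2cc[nH]c2c1Br | intermediate (not isolated)
10 | 3,5,7-tribromo-6-methoxy-1H-indole | COc1c(Br)cc2c(Br)c[nH]c2c1Br | target

## Step count and least certain steps

Total steps: 5. Longest linear sequence: 5 (fully linear from 1).

**Step 3 (key step).**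
- Risks:
  - In the acid stage, retro-aza-Michael opening followed by a 1,2-shift of the side chain (dienone–phenol rearrangement) may outrun the loss of methanol. Ionisation at C3a is slowed by the two bromines and the neighbouring sulfonamide.
  - In the oxidation stage, the electron-poor dibromophenol may react sluggishly or lose a benzylic proton towards a quinone methide instead of capturing methanol.
- Fallback (sets out from 1, returns at 8): the N1–C7a bond is made on the intact arene by directed C–H palladation instead of by dearomatization. Compound 1 is dibrominated as its salt to 3,5-dibromotyramine F1. F1 is acylated with picolinic acid to N-[2-(3,5-dibromo-4-hydroxyphenyl)ethyl]picolinamide F2, which is O-methylated to N-[2-(3,5-dibromo-4-methoxyphenyl)ethyl]picolinamide F3. Catalytic Pd(OAc)2 with PhI(OAc)2 in hot toluene should then close 5,7-dibromo-6-methoxy-1-picolinoylindoline F4 through a six-membered palladacycle and C–N reductive elimination from Pd(IV). This is a known indoline synthesis that involves no Pd(0), so aryl bromides are tolerated, and the mirror symmetry of the ring again removes any regiochemical choice. Basic hydrolysis of the amide gives 8.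

**Step 5.**
- Risks:
  - One reagent does two jobs at different rates, so bromination may run on to C2 in molecules that aromatise early while others are still indolines.
  - Any HBr that escapes the buffer may degrade or isomerise the N–H 3-bromoindole.
- Fallback (sets out from 7, isolated before the thiol is added in step 4, returns at 10): oxidation and bromination are carried out on the protected nitrogen, and the sensitive N–H compound is released last. Wohl–Ziegler bromination of 7 at benzylic C3 with spontaneous loss of HBr should give 5,7-dibromo-6-methoxy-1-(2-nitrophenylsulfonyl)-1H-indole F5. Electrophilic bromination of this deactivated indole stops cleanly at C3 to give 3,5,7-tribromo-6-methoxy-1-(2-nitrophenylsulfonyl)-1H-indole F6. Thiolate denosylation under the mild, non-acidic and non-oxidising conditions of step 4 gives 10.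

**Step 4.**
- Risks:
  - The thiolate may attack the O-methyl group in an SN2 demethylation, since 2,6-dibromophenoxide is a good leaving group.
  - Methylation of the doubly ortho-substituted phenoxide may be slow, so that unmethylated material enters the deprotection.
- Fallback (sets out from 6, returns at 9): 6 is methylated as before and 7 is isolated. Instead of a thiol, a non-nucleophilic base (DBU or Cs2CO3 in hot DMF) removes H-2 and expels 2-nitrobenzenesulfinate from N1. This is the 1,2-elimination used to aromatise N-sulfonyl pyrrolines, dihydroquinolines and indolines, and the 3H-indole so formed tautomerises to 9. The sulfonyl group then acts as the internal oxidant, no thiolate meets the methyl ether, and 8 is bypassed. Step 5 is run on 9 with one equivalent of NBS.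

## Further compounds

F1 | step 3 | 3,5-dibromotyramine, 4-(2-aminoethyl)-2,6-dibromophenol | NCCc1cc(Br)c(O)c(Br)c1
F2 | step 3 | N-[2-(3,5-dibromo-4-hydroxyphenyl)ethyl]picolinamide | O=C(NCCc1cc(Br)c(O)c(Br)c1)c1ccccn1
F3 | step 3 | N-[2-(3,5-dibromo-4-methoxyphenyl)ethyl]picolinamide | COc1c(Br)cc(CCNC(=O)c2ccccn2)cc1Br
F4 | step 3 | 5,7-dibromo-6-methoxy-1-picolinoylindoline | COc1c(Br)cc2c(c1Br)N(C(=O)c1ccccn1)CC2
F0 | step 4 | none | none
F5 | step 5 | 5,7-dibromo-6-methoxy-1-(2-nitrophenylsulfonyl)-1H-indole | COc1c(Br)cc2ccn(S(=O)(=O)c3ccccc3[N+](=O)[O-])c2c1Br
F6 | step 5 | 3,5,7-tribromo-6-methoxy-1-(2-nitrophenylsulfonyl)-1H-indole | COc1c(Br)cc2c(Br)cn(S(=O)(=O)c3ccccc3[N+](=O)[O-])c2c1Br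
A1 | alternative 1 | 6-methoxy-1H-indole | COc1ccc2cc[nH]c2c1
A2 | alternative 1 | 6-methoxyindoline | COc1ccc2c(c1)NCC2
A3 | alternative 1 | 3-bromo-6-methoxy-1H-indole | COc1ccc2c(Br)c[nH]c2c1
A4 | alternative 2 | 1,3-dibromo-2-methoxy-4-nitrobenzene | COc1c(Br)ccc([N+](=O)[O-])c1Br
A5 | alternative 2 | 2,6-dibromoanisole | COc1c(Br)cccc1Br
A6 | alternative 3 | 3,5-dibromo-4-methoxybenzaldehyde | COc1c(Br)cc(C=O)cc1Br
A7 | alternative 3 | methyl (Z)-2-azido-3-(3,5-dibromo-4-methoxyphenyl)acrylate | COC(=O)/C(N=[N+]=[N-])=C/c1cc(Br)c(OC)c(Br)c1
A8 | alternative 3 | methyl 5,7-dibromo-6-methoxy-1H-indole-2-carboxylate | COC(=O)c1cc2cc(Br)c(OC)c(Br)c2[nH]1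
A9 | alternative 3 | 5,7-dibromo-6-methoxy-1H-indole-2-carboxylic acid | COc1c(Br)cc2cc(C(=O)O)[nH]c2c1Br
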